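5 questions stood: which flask gives the best share of E in all that became E or L (the selectivity), and what that share is in each flask.

all flasks: Z 0.052 M
- summer: J 2.5 equiv; G 2 mol%; temperature −5 °C; run made earlier
- alpha: J 2.50 equiv; G 1 mol%; temperature −5 °C; time 20 h
- gamma: J 2.50 equiv; G 1 mol%; temperature 25 °C; time 20 h
- zeta: J 2.50 equiv; G 1 mol%; temperature −20 °C; time 20 h
- epsilon: J 2.50 equiv; G 1 mol%; temperature 10 °C; time 20 h

1. the best flask by share of E in all that became E or L; "all alike" if 1.5 percentage points covers them all (alpha / gamma / zeta / epsilon / all alike)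
2. share of E in all that became E or L, alpha
3. share of E in all that became E or L, gamma
4. share of E in all that became E or L, zeta
5. share of E in all that became E or L, epsilon

- the earlier runs were read with a standard deviation of 1.5 percentage points
- the earlier runs do not show what temperature does; that part of a forecast is a guess
- no earlier run changes the charge of G; that part of a forecast is a guess

summer run (percent of the Z charged)

| time / h | E / % | L / % |
|---|---|---|
| 0.500 | 0 | 0 |
| 0.833 | 3 | 0 |
| 1.33 | 3 | 4 |
| 2.00 | 2 | 3 |
| 4.00 | 3 | 8 |
| 6.00 | 7 | 14 |

(readings scatter by 1.5 percentage points)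

The summer run showed no effect of temperature, and it held 2 mol% of G against 1 mol% in alpha, so both effects were guesses. But it did show a pace. I let R be the part of the charge not yet E or L. If R falls by a pseudo-first-order law, dR/dt = −kR integrates to R = exp(−kt), so a single reading yields k. The last reading, at 6.00 h, gave R = 79.0%, and so 17.6 h for the conversion half-time H, the time in which R halves at that constant pace. This is a reading and carries the scatter of 1.5 percentage points. If the pace follows G, which is a guess, alpha has H = 35.3 h. Its 20 h is then 0.567 of H, so I expected alpha to stop with R near 67.5%, still on its way. H gave no share, so the forecast's shares do not rest on it.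

The forecast gave 33% for alpha, 27% for gamma, 37% for zeta and 30% for epsilon, and it named zeta as the tentative best, assuming as a guess that “colder conditions modestly favour the lower-barrier path”.

The flasks gave 14.2% in alpha, 2.15% in gamma, 34.9% in zeta and 5.57% in epsilon, so zeta was best, as forecast, while gamma lay 25 points below its forecast.

    X → L (k = 2.20 × 10⁻⁴ min⁻¹, Ea = 87.0 kJ mol⁻¹)
    J ⇌ D (K = 0.860, k = 2.70 × 10⁻⁴ min⁻¹, Ea = 81.0 kJ mol⁻¹, ΔH = −79.0 kJ mol⁻¹)
    J + G + X → G + E (k = 2.10 L² mol⁻² min⁻¹, Ea = 40.0 kJ mol⁻¹)
    Z + G → G + X (k = 0.690 L mol⁻¹ min⁻¹, Ea = 37.0 kJ mol⁻¹)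
    (constants at −20 °C)

In zeta at 20 h, R stood at 93.4%, which gives H = 202 h, or 10.1 times the time run. That flask was not at rest, with Z at 65.0% and X, the species formed on the way, at 28.4%. In gamma the state at 10.0 h gives H = 2.30 h, so 20 h holds 8.70 such half-times. Gamma ended with Z at 0.221%, and its share stood at 2.15% at 200 h. Zeta kept no constant pace: at 200 h its R stood at 10.2%, not the 50.3% that H gave, and its share had fallen from 34.9% to 26.8%.

(The data come from a simulation with constants of no real substance; scatter was added.)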